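The numbers stand for no real mixture; the run is a simulation.

The target forms from dissolved electrophile, and dissolved electrophile comes from a solid that feeds the solution slowly.

solid electrophile 0.10 M; nucleophile 0.110 M; free base 0.0300 M; time 6.0 d

    electrophile + nucleophile → acid set free + target (k1 = 0.19 L mol⁻¹ h⁻¹)
    nucleophile + acid set free ⇌ protonated nucleophile, settled at all times (K2 = 660 L mol⁻¹)
    acid set free + free base ⇌ salt of the base, settled at all times (K3 = 1.0 × 10⁵ L mol⁻¹)
    acid set free → by-product carried off (k4 = 0.0086 h⁻¹)
    solid electrophile ⇌ electrophile, rate k5*(cs5 - [electrophile]) while solid is left; crystals form when [electrophile] > cs5 (cs5 = 38 mM, k5 = 0.011 h⁻¹)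
    nucleophile + target → over-reaction product (k6 = 0.55 L mol⁻¹ h⁻¹)

- part of the solid electrophile that has reacted (what has only dissolved counts as not reacted) at 6.0 d
- share of the unused nucleophile that is free and not bound as protonated nucleophile, at 6.0 d

Your hunch, free base spent one for one against the solid, gives 30.0%, but the feed gives another number. With nucleophile as charged, electrophile disappears with the pseudo-first-order constant 0.0209 h⁻¹. So [electrophile] climbs, within about 31.3 h, to the level 13.1 mM, where dissolution supplies what the reaction takes. That rate is 0.274 mM h⁻¹, which over the run, less the lag, makes 30.9 mM.

The correction is the lost nucleophile. The half-life of target by over-reaction, 0.48 d, is shorter than that of electrophile, 1.4 d, so each reacted electrophile soon takes a second nucleophile. The mean deficit over the run is then about that same amount, leaving 0.0791 M. Repeating the sum with this value gives 25.5 mM, the reacted amount, electrophile consumed per litre of solution. It holds no term in the charge of solid while solid is left; dividing by the charge gives 25.5%.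

Free base binds acid ahead of nucleophile, 3000 against 73, and the reacted amount stays below the base charge. Your cap is therefore not reached by 6.0 d, and the two balances leave 96.4% of the nucleophile free.

The forecast gives 26% and 97%: “Slow dissolution limits the reaction”. My two numbers lie slightly below these.

The flask gives 26.1% and 97.3%, which is 26.1 mM reacted against the reckoned 25.5 mM, with 57.7% of the solid undissolved at 6.00 d. In the neighbour, the same flask with 0.40 M of solid electrophile, the reacted amount stays and the charge grows, so 25.5 mM predicts 6.38%. That neighbour gives 6.52%, which is 26.1 mM reacted, about as much as in the first flask, and 97.3% of its unused nucleophile is free.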